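A one-step picture, solid substrate straight to target, gives a plateau and no best time, but in Tuesday's run target climbs to 70.1% at 0.625 d, with the solid substrate reading 0.2%, and is down to 2.4% at 6.00 d.

| flask | solid substrate | enzyme | remark | time |
|---|---|---|---|---|
| Tuesday's | 0.010 M | 1.4 µM | run made earlier |  |
| Monday's | 0.010 M | 2.2 µM | run made earlier |  |
| Friday's | 0.015 M | 1 µM | run made earlier |  |
| flask | 0.010 M | 1.0 µM |  | 6.0 d |

- Tuesday's (time / d: target / %, solid substrate / %): 0.167: 22.6, 44.0; 0.333: 61.9, 0; 0.625: 70.1, 0.2; 1.25: 50.0, 0; 3.00: 16.4, 0.2; 6.00: 2.4, 0
- Monday's (time / d: target / %, solid substrate / %): 0.167: 27.9, 43.6; 0.333: 68.1, 0; 0.625: 61.9, 0; 1.25: 34.4, 0.3; 3.00: 5.0, 0.3; 6.00: 0.2, 0.5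
- Friday's (time / d: target / %, solid substrate / %): 0.167: 11.9, 64.0; 0.417: 48.2, 21.0; 1.04: 69.3, 0.2; 2.50: 36.6, 0; 6.00: 6.8, 0

(standard deviation of a reading: 0.3 percentage points)

- solid, in amounts per volume of the solution: solid substrate
- candidate steps: starting material + enzyme -> target + enzyme; solid substrate <-> starting material; enzyme + target -> enzyme + over-reaction product
- at the start none of the solid substrate is in solution

- the best time, 6.0 d at the latest, for target
- the amount of target, in percent of the solid substrate charged, at that time
- earliest time at which at least nineteen twentieths of that best amount are there, in d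
- latest time at which they still are, in d

Between two late readings of each run, the logarithm of target falls at a slope that follows [enzyme], the pseudo-first-order picture of the candidate step in which enzyme turns target into over-reaction product. That slope per unit of enzyme, called here the loss constant, reads 19000 M⁻¹ h⁻¹ in Tuesday's run, 20900 M⁻¹ h⁻¹ in Monday's and 20000 M⁻¹ h⁻¹ in Friday's, and this last reading is the loss constant carried on. Turned round, the question is what a flask needs for target already formed, counted apart from any made later, to keep at least half of itself through the time allowed: the loss constant times [enzyme] times that time has to stay under 0.693. This flask, at 1.0 µM and 6.0 d, stands at 2.89, which is 4.17 times that line. Its target half-life of 1.44 d is shorter than the time allowed, so the reckoning here commits to an early peak to be harvested, not a hold to the end.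

The forecast puts the best at 74.5% at 0.71 d, with the window from 0.52 d to 1.02 d, and has among its grounds that “The late decay of target is first order”.

The flask gives 73.5% at 0.595 d, with the window from 0.447 d to 0.855 d.

    starting material + enzyme → target + enzyme, rate k1*[starting material]^2.5*[enzyme]/(1 + ([starting material]/Kh1)^2.5) (4.10 mM, k = 5.40 × 10⁵ M⁻²·⁵ s⁻¹)
    solid substrate ⇌ starting material, rate k2*(cs2 - [starting material]) while solid is left; crystals form when [starting material] > cs2 (solubility = 9.50 mM, k = 0.190 h⁻¹)
    enzyme + target → enzyme + over-reaction product (k = 20000 M⁻¹ h⁻¹)

In the flask at 6.00 d, target is made at 0.0636 of the rate at which it is used up, each step taken net, which is more slowly than it is used up. The loss constant, applied to the 28.0% at 3.00 d, gives 6.62% at the end, against 7.20% in the flask.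

For the neighbour charged with 2.5 × 10⁻⁷ M of enzyme, the same product comes to 0.721, beside the line at 0.693, so by this reckoning target counted over the whole time allowed keeps 48.6% of itself. Computed, that neighbour peaks at 74.4% and ends with more target, 51.8%, than over-reaction product, 43.2%.

(The data are simulated for substances that don't exist; scatter was added.)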